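**Retrosynthetic overview**

1. Numbering used here: the bicycle is a 3,7-dioxabicyclo[3.3.0]octane with bridgeheads C1 and C5; C2 carries the benzofuranyl group and C6 the syringyl group. Ring B = C1–C2–O3–C4–C5, ring C = C5–C6–O7–C8–C1, ring A = the dihydrofuran ring of the benzofuran. The SMILES is read as ring A 2,3-cis (2S,3S) and the bicycle exo,exo (1R,2S,5R,6S).
2. After a final desilylation, rings B and C are unzipped in one operation to the epoxy allyl ether 21: ring C last through the O7–C6 bond, ring B through the C1–C5 bond.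
3. Enabling feature: C1 is β to O7 through C8, so C8/O7/C1 can be stored as an epoxide that trivalent titanium opens to a C1 radical. The C5=C6 bond of a sinapyl ether, tethered through O3–C4, is the acceptor, and C6, benzylic to the trioxygenated syringyl ring, passes from radical to cation and is captured by O7.
4. Ether 21 comes from epoxy alcohol 14 and sinapyl bromide 20 (from syringaldehyde); a Sharpless kinetic resolution sets C2, the only stereocentre that steers the key step.
5. Ring A is made first by an enantioselective, cis-selective rhodium-carbenoid C–H insertion of aryldiazoacetate 8 (from 4-bromo-2-methoxyphenol, vanillin and ethyl diazoacetate). Ring order: A, then B, then C.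

Key step: step 16

Assumption: Rh2(R-PTTL)4 is taken to deliver the (2S)-configured cis ester (the (S)-leucinate catalysts being taken to give the 2R series); if the sense is the reverse, the antipodal catalyst is used with no other change.
Remark: ring A is the less stable cis isomer, so no step after step 6 uses an epimerising base or a strong acid.

**Route**

Step 1
Reactants: 1 vanillin
Product: 2 3-methoxy-4-(triisopropylsilyloxy)benzaldehyde
Conditions: TIPSCl, imidazole, DMF, rt
Reagents that add atoms: triisopropylsilyl chloride, CC(C)[Si](Cl)(C(C)C)C(C)C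
Why: Phenol silylation; the triisopropylsilyl ether should survive the hydride, organolithium and alkoxide steps and falls to fluoride at the end.

Step 2
Reactants: 2 3-methoxy-4-(triisopropylsilyloxy)benzaldehyde
Product: 3 [3-methoxy-4-(triisopropylsilyloxy)phenyl]methanol
Conditions: NaBH4, MeOH, 0 °C
Reagents that add atoms: none
Why: Borohydride reduction of an aryl aldehyde, which leaves the aryl silyl ether untouched at 0 °C.

Step 3
Reactants: 4 4-bromo-2-methoxyphenol
Product: 5 4-bromo-2-iodo-6-methoxyphenol
Conditions: I2, NaHCO3, THF–H2O, rt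
Reagents that add atoms: iodine, II
Why: Electrophilic aromatic iodination of the phenol/phenoxide; the para position is blocked by bromine, so iodine should enter ortho to the hydroxyl group.

Step 4
Reactants: 5 4-bromo-2-iodo-6-methoxyphenol; 3 [3-methoxy-4-(triisopropylsilyloxy)phenyl]methanol
Product: 6 5-bromo-1-iodo-3-methoxy-2-{[3-methoxy-4-(triisopropylsilyloxy)phenyl]methoxy}benzene
Conditions: PPh3, DIAD, THF, 0 °C → rt
Reagents that add atoms: none
Why: Mitsunobu etherification of an acidic phenol with a primary benzylic alcohol, which avoids the labile p-silyloxybenzyl halide.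

Step 5
Reactants: 6 aryl iodide; 7 ethyl diazoacetate
Product: 8 ethyl 2-(5-bromo-3-methoxy-2-{[3-methoxy-4-(triisopropylsilyloxy)phenyl]methoxy}phenyl)-2-diazoacetate
Conditions: Pd(PPh3)4 (5 mol %), Ag2CO3 (0.5 equiv), Et3N (1.3 equiv), toluene, rt
Reagents that add atoms: none
Why: Palladium-catalysed cross-coupling of an aryl iodide with the C–H bond of a diazoacetate (oxidative addition of zerovalent palladium, palladation of the diazo carbon, reductive elimination with the diazo group kept); at room temperature the C–I bond should react and the C–Br bond should not.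

Step 6
Reactants: 8 aryldiazoacetate
Product: 9 ethyl (2S,3R)-5-bromo-7-methoxy-2-[3-methoxy-4-(triisopropylsilyloxy)phenyl]-2,3-dihydrobenzofuran-3-carboxylate (2,3-cis)
Conditions: dirhodium tetrakis[N-phthaloyl-(R)-tert-leucinate], Rh2(R-PTTL)4 (1–2 mol %), toluene, −78 °C
Reagents that add atoms: none
Why: Intramolecular 1,5 C–H insertion of the donor/acceptor rhodium carbenoid into the benzylic ether methylene closes ring A; the concerted, kinetically controlled insertion should give the 2,3-cis ester, and the chiral carboxylate ligands select one of the two enantiotopic benzylic hydrogens, which sets C2 and C3 together.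

Step 7
Reactants: 9 cis ester
Product: 10 {(2S,3S)-5-bromo-7-methoxy-2-[3-methoxy-4-(triisopropylsilyloxy)phenyl]-2,3-dihydrobenzofuran-3-yl}methanol (2,3-cis)
Conditions: i-Bu2AlH (3 equiv), CH2Cl2, −78 → −20 °C; aq. potassium sodium tartrate
Reagents that add atoms: none
Why: Ester reduction with a non-basic aluminium hydride at low temperature, so that the acidic benzylic C3–H is not epimerised to the trans series (the descriptor at C3 changes from R to S only through the CIP priorities).

Step 8
Reactants: 10 primary alcohol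
Product: 11 (2S,3S)-5-bromo-3-[(tert-butyldimethylsilyloxy)methyl]-7-methoxy-2-[3-methoxy-4-(triisopropylsilyloxy)phenyl]-2,3-dihydrobenzofuran
Conditions: TBSCl, imidazole, DMF, rt
Reagents that add atoms: tert-butyldimethylsilyl chloride, CC(C)(C)[Si](C)(C)Cl
Why: Standard silylation of a primary alcohol, needed before the organolithium and alkoxide steps.

Step 9
Reactants: 11 aryl bromide; 12 acrolein
Product: 13 1-{(2S,3S)-3-[(tert-butyldimethylsilyloxy)methyl]-7-methoxy-2-[3-methoxy-4-(triisopropylsilyloxy)phenyl]-2,3-dihydrobenzofuran-5-yl}prop-2-en-1-ol, mixture of the two carbinol epimers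
Conditions: n-BuLi, THF, −78 °C; then 12, −78 °C; H2O
Reagents that add atoms: none
Why: Bromine–lithium exchange followed by 1,2-addition of the aryllithium to acrolein; the remote stereocentres of ring A exert no control, so both carbinol epimers should form.

Step 10
Reactants: 13 allylic alcohol (mixture of carbinol epimers)
Product: 14 (R)-{(2S,3S)-3-[(tert-butyldimethylsilyloxy)methyl]-7-methoxy-2-[3-methoxy-4-(triisopropylsilyloxy)phenyl]-2,3-dihydrobenzofuran-5-yl}[(S)-oxiran-2-yl]methanol
Conditions: Ti(OiPr)4 (0.2 equiv), D-(−)-diisopropyl tartrate (0.25 equiv), t-BuOOH (0.55 equiv), 4 Å MS, CH2Cl2, −20 °C, stopped near half conversion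
Reagents that add atoms: tert-butyl hydroperoxide, CC(C)(C)OO
Why: Sharpless kinetic resolution, here a reagent-controlled choice between the two carbinol epimers: with the D-(−)-tartrate the (S)-allylic alcohol should be epoxidised fast and erythro-selectively, which fixes the future C2 (called R in 14 only because of the CIP priorities), while the slow (R)-epimer is left and separated.

Step 11
Reactants: 15 syringaldehyde
Product: 16 3,5-dimethoxy-4-(triisopropylsilyloxy)benzaldehyde
Conditions: TIPSCl, imidazole, DMAP (cat.), DMF, 40 °C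
Reagents that add atoms: triisopropylsilyl chloride, CC(C)[Si](Cl)(C(C)C)C(C)C
Why: Silylation of the hindered 2,6-dimethoxyphenol, which gives a base-stable ether.

Step 12
Reactants: 16 silylated syringaldehyde; 17 triethyl phosphonoacetate
Product: 18 ethyl (E)-3-[3,5-dimethoxy-4-(triisopropylsilyloxy)phenyl]prop-2-enoate
Conditions: NaH, THF, 0 °C → rt
Reagents that add atoms: none
Why: Horner–Wadsworth–Emmons olefination, which should give the (E)-cinnamate.

Step 13
Reactants: 18 cinnamate
Product: 19 (E)-3-[3,5-dimethoxy-4-(triisopropylsilyloxy)phenyl]prop-2-en-1-ol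
Conditions: i-Bu2AlH (2.5 equiv), CH2Cl2, −78 °C; aq. potassium sodium tartrate
Reagents that add atoms: none
Why: 1,2-Reduction of an unsaturated ester to the allylic alcohol with retention of the (E)-alkene.

Step 14
Reactants: 19 protected sinapyl alcohol
Product: 20 (E)-3-[3,5-dimethoxy-4-(triisopropylsilyloxy)phenyl]prop-2-enyl bromide
Conditions: CBr4, PPh3, CH2Cl2, 0 °C; used at once
Reagents that add atoms: carbon tetrabromide, BrC(Br)(Br)Br
Why: Appel bromination under neutral conditions, suited to an ionisable, electron-rich cinnamyl system.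

Step 15
Reactants: 14 epoxy alcohol; 20 sinapyl bromide
Product: 21 (2S,3S)-3-[(tert-butyldimethylsilyloxy)methyl]-5-[(R)-{(E)-3-[3,5-dimethoxy-4-(triisopropylsilyloxy)phenyl]prop-2-enyloxy}[(S)-oxiran-2-yl]methyl]-7-methoxy-2-[3-methoxy-4-(triisopropylsilyloxy)phenyl]-2,3-dihydrobenzofuran
Conditions: NaH (1.2 equiv), Bu4NI (cat.), THF–DMF, 0 °C → rt
Reagents that add atoms: none
Why: Williamson etherification of the secondary alkoxide with a reactive allylic bromide at low temperature in an aprotic medium, where Payne rearrangement of the epoxy alkoxide should be slower than alkylation; no stereocentre is touched.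

Step 16
Reactants: 21 epoxy sinapyl ether
Product: 24 tris-silyl ether of the target, via benzyltitanium tetrahydrofuran 22 (not isolated), via benzylic iodide 23 (not isolated)
Conditions: Cp2TiCl (3 equiv, from Cp2TiCl2 and Zn dust in THF, decanted from Zn), added slowly to 21 in THF, rt; then I2 (1.5 equiv), THF, rt → 40 °C; aq. Na2S2O3
Reagents that add atoms: none
Why: Cp2TiCl (trivalent titanium) opens the epoxide by single-electron transfer to the secondary β-titanoxy radical at C1, which adds 5-exo-trig to the sinapyl alkene (ring B, C1–C5 bond) and leaves a benzylic C6 radical that a second Cp2TiCl captures as 22; iodine turns 22 into iodide 23, whose ionisation to the benzylic, quinone-methide-like cation is followed by 5-exo attack of the C8 titanium alkoxide (O7–C6 bond), closing ring C as the last ring. The closest known reaction type is the titanocene-mediated radical cyclisation of epoxy cinnamyl ethers with iodine-induced etherification, known for simple 2,6-diaryl-3,7-dioxabicyclo[3.3.0]octanes. The only stereocentre of 21 that steers the step is C2: in the chair-like 5-exo transition state its aryl group is pseudo-equatorial, so C1 (a planar radical, the epoxide configuration being erased) should end trans to that aryl group and C5 cis to the C8 arm, the only arrangement that can close the cis-fused bicycle. C6 is set in the ionic closure, where the cation rotamer with H-6 turned towards ring B should be attacked so that the syringyl group lands exo on the convex face. The step needs radical formation at the secondary carbon (intrinsic to epoxide opening by Cp2TiCl), cyclisation faster than reduction or elimination of the β-titanoxy radical (secured by the styrene-type acceptor and slow addition), and an intact cis ring A (no strong acid, no radical or cationic site on ring A). Both epoxide epimers and both alkene geometries would converge on the same product, so the step is stereoconvergent.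

Step 17
Reactants: 24 tris-silyl ether of the target
Product: 25 CNP0126146.1
Conditions: Bu4NF (4 equiv), AcOH (4 equiv), THF, 0 °C → rt
Reagents that add atoms: none
Why: Buffered fluoride desilylation removes the two aryl triisopropylsilyl ethers and the primary silyl ether without base or acid strong enough to open ring A or the benzylic ethers of rings B and C.

**Compound list**

1 | vanillin | O=Cc1ccc(O)c(OC)c1 | starting material
2 | 3-methoxy-4-(triisopropylsilyloxy)benzaldehyde | O=Cc1ccc(O[Si](C(C)C)(C(C)C)C(C)C)c(OC)c1 | intermediate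
3 | [3-methoxy-4-(triisopropylsilyloxy)phenyl]methanol | OCc1ccc(O[Si](C(C)C)(C(C)C)C(C)C)c(OC)c1 | intermediate
4 | 4-bromo-2-methoxyphenol | Oc1ccc(Br)cc1OC | starting material
5 | 4-bromo-2-iodo-6-methoxyphenol | Oc1c(I)cc(Br)cc1OC | intermediate
6 | 5-bromo-1-iodo-3-methoxy-2-{[3-methoxy-4-(triisopropylsilyloxy)phenyl]methoxy}benzene | COc1cc(Br)cc(I)c1OCc1ccc(O[Si](C(C)C)(C(C)C)C(C)C)c(OC)c1 | intermediate
7 | ethyl diazoacetate | CCOC(=O)C=[N+]=[N-] | starting material
8 | ethyl 2-(5-bromo-3-methoxy-2-{[3-methoxy-4-(triisopropylsilyloxy)phenyl]methoxy}phenyl)-2-diazoacetate | CCOC(=O)C(=[N+]=[N-])c1cc(Br)cc(OC)c1OCc1ccc(O[Si](C(C)C)(C(C)C)C(C)C)c(OC)c1 | intermediate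
9 | ethyl (2S,3R)-5-bromo-7-methoxy-2-[3-methoxy-4-(triisopropylsilyloxy)phenyl]-2,3-dihydrobenzofuran-3-carboxylate (cis) | COc1cc([C@H]2Oc3c(OC)cc(Br)cc3[C@H]2C(=O)OCC)ccc1O[Si](C(C)C)(C(C)C)C(C)C | intermediate
10 | {(2S,3S)-5-bromo-7-methoxy-2-[3-methoxy-4-(triisopropylsilyloxy)phenyl]-2,3-dihydrobenzofuran-3-yl}methanol (cis) | COc1cc([C@H]2Oc3c(OC)cc(Br)cc3[C@H]2CO)ccc1O[Si](C(C)C)(C(C)C)C(C)C | intermediate
11 | (2S,3S)-5-bromo-3-[(tert-butyldimethylsilyloxy)methyl]-7-methoxy-2-[3-methoxy-4-(triisopropylsilyloxy)phenyl]-2,3-dihydrobenzofuran | COc1cc([C@H]2Oc3c(OC)cc(Br)cc3[C@H]2CO[Si](C)(C)C(C)(C)C)ccc1O[Si](C(C)C)(C(C)C)C(C)C | intermediate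
12 | acrolein | C=CC=O | starting material
13 | 1-aryl-prop-2-en-1-ol on C5 of the ring A unit of 11, mixture of carbinol epimers | COc1cc([C@H]2Oc3c(OC)cc(C(O)C=C)cc3[C@H]2CO[Si](C)(C)C(C)(C)C)ccc1O[Si](C(C)C)(C(C)C)C(C)C | intermediate
14 | (R)-aryl[(S)-oxiran-2-yl]methanol on C5 of the ring A unit (erythro) | COc1cc([C@H]2Oc3c(OC)cc([C@@H](O)[C@@H]4CO4)cc3[C@H]2CO[Si](C)(C)C(C)(C)C)ccc1O[Si](C(C)C)(C(C)C)C(C)C | intermediate
15 | syringaldehyde | O=Cc1cc(OC)c(O)c(OC)c1 | starting material
16 | 3,5-dimethoxy-4-(triisopropylsilyloxy)benzaldehyde | O=Cc1cc(OC)c(O[Si](C(C)C)(C(C)C)C(C)C)c(OC)c1 | intermediate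
17 | triethyl phosphonoacetate | CCOC(=O)CP(=O)(OCC)OCC | starting material
18 | ethyl (E)-3-[3,5-dimethoxy-4-(triisopropylsilyloxy)phenyl]prop-2-enoate | CCOC(=O)/C=C/c1cc(OC)c(O[Si](C(C)C)(C(C)C)C(C)C)c(OC)c1 | intermediate
19 | (E)-3-[3,5-dimethoxy-4-(triisopropylsilyloxy)phenyl]prop-2-en-1-ol | OC/C=C/c1cc(OC)c(O[Si](C(C)C)(C(C)C)C(C)C)c(OC)c1 | intermediate
20 | (E)-3-[3,5-dimethoxy-4-(triisopropylsilyloxy)phenyl]prop-2-enyl bromide | BrC/C=C/c1cc(OC)c(O[Si](C(C)C)(C(C)C)C(C)C)c(OC)c1 | intermediate
21 | epoxy sinapyl ether (R-configured ether carbon, S-oxirane) on C5 of the ring A unit | COc1cc([C@H]2Oc3c(OC)cc([C@@H](OC/C=C/c4cc(OC)c(O[Si](C(C)C)(C(C)C)C(C)C)c(OC)c4)[C@@H]4CO4)cc3[C@H]2CO[Si](C)(C)C(C)(C)C)ccc1O[Si](C(C)C)(C(C)C)C(C)C | intermediate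
22 | benzyltitanium tetrahydrofuran: ring B closed, C6 bound to Cp2TiCl, C8–O bound to Cp2TiCl, C6 unassigned (cyclopentadienyl drawn sigma-bonded) | COc1cc([C@H]2Oc3c(OC)cc([C@H]4OC[C@H](C([Ti](Cl)(C5C=CC=C5)C5C=CC=C5)c5cc(OC)c(O[Si](C(C)C)(C(C)C)C(C)C)c(OC)c5)[C@@H]4CO[Ti](Cl)(C5C=CC=C5)C5C=CC=C5)cc3[C@H]2CO[Si](C)(C)C(C)(C)C)ccc1O[Si](C(C)C)(C(C)C)C(C)C | intermediate (not isolated)
23 | benzylic iodide: ring B closed, iodine on C6, C8–O bound to Cp2TiCl, C6 unassigned | COc1cc([C@H]2Oc3c(OC)cc([C@H]4OC[C@H](C(I)c5cc(OC)c(O[Si](C(C)C)(C(C)C)C(C)C)c(OC)c5)[C@@H]4CO[Ti](Cl)(C5C=CC=C5)C5C=CC=C5)cc3[C@H]2CO[Si](C)(C)C(C)(C)C)ccc1O[Si](C(C)C)(C(C)C)C(C)C | intermediate (not isolated)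
24 | tris-silyl ether of the target (two aryl triisopropylsilyl ethers, one primary tert-butyldimethylsilyl ether) | COc1cc([C@H]2Oc3c(OC)cc([C@H]4OC[C@H]5[C@@H]4CO[C@@H]5c4cc(OC)c(O[Si](C(C)C)(C(C)C)C(C)C)c(OC)c4)cc3[C@H]2CO[Si](C)(C)C(C)(C)C)ccc1O[Si](C(C)C)(C(C)C)C(C)C | intermediate
25 | CNP0126146.1, 4-[(1S,3aR,4S,6aR)-4-{(2S,3S)-3-(hydroxymethyl)-2-(4-hydroxy-3-methoxyphenyl)-7-methoxy-2,3-dihydrobenzofuran-5-yl}tetrahydro-1H,3H-furo[3,4-c]furan-1-yl]-2,6-dimethoxyphenol | COc1cc([C@H]2Oc3c(OC)cc([C@H]4OC[C@H]5[C@@H]4CO[C@@H]5c4cc(OC)c(O)c(OC)c4)cc3[C@H]2CO)ccc1O | target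

**Step count and risks**

Total step count: 17. Longest linear sequence: 12 steps (steps 1, 2, 4–10, 15, 16, 17, from vanillin).

Steps most likely to fail:

1. Step 16. The β-titanoxy radical may be reduced or eliminated before it cyclises, the oxidative closure of ring C may stay incomplete, or the facial selectivity at C6 may be poor. Fallback, from 21 back to 24: the titanocene cyclisation is run alone and quenched with dilute acid, which should give the 4-benzyl-3-(hydroxymethyl)tetrahydrofuran alcohol F1 with ring B in place. Ring C is then closed in a separate ionic step by benzylic oxidation of the syringyl-CH2 group with DDQ (CH2Cl2, 0 °C), the cation being trapped by the C8 hydroxyl group to give 24.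

2. Step 10. Epoxidation of a monosubstituted alkene is slow, the electron-rich benzylic alcohol may ionise under the titanium Lewis acid, and half of the material is the wrong epimer. Fallback, from 11 back to 14, with the carbinol centre set by a catalyst instead of a resolution: bromine–lithium exchange of 11 and quench with DMF give the aldehyde F2. Addition of trimethylsilylacetylene with Me2Zn and the matching ProPhenol ligand should give the (R)-propargylic alcohol F3. Cleavage of the C–Si bond (K2CO3, MeOH, 0 °C, brief) gives the terminal alkyne F4. Semi-hydrogenation (H2, Pd/CaCO3 poisoned with Pb(OAc)2, quinoline) gives the single (S)-allylic alcohol F5. F5 is epoxidised at full conversion in the matched sense with Ti(OiPr)4, D-(−)-diisopropyl tartrate and t-BuOOH to give 14.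

3. Step 5. Oxidative addition and palladation may be slow at the ortho-alkoxy iodide, and palladium may decompose the diazo ester. Fallback, from 6 back to 8, with the diazo group introduced after the C–C bond: 6 is coupled with the Reformatsky reagent BrZnCH2CO2Et (Pd(PPh3)4, THF–DMPU, 50 °C, iodide-selective) to give the ethyl arylacetate F6. Diazo transfer with 4-acetamidobenzenesulfonyl azide and DBU in MeCN (Regitz) then gives 8.

Further compounds
F1 | step 16 | {(2S,3R,4R)-configured ring B alcohol: 2-(ring A aryl)-4-[3,5-dimethoxy-4-(triisopropylsilyloxy)benzyl]tetrahydrofuran-3-yl}methanol | COc1cc([C@H]2Oc3c(OC)cc([C@H]4OC[C@H](Cc5cc(OC)c(O[Si](C(C)C)(C(C)C)C(C)C)c(OC)c5)[C@@H]4CO)cc3[C@H]2CO[Si](C)(C)C(C)(C)C)ccc1O[Si](C(C)C)(C(C)C)C(C)C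
F2 | step 10 | (2S,3S)-3-[(tert-butyldimethylsilyloxy)methyl]-7-methoxy-2-[3-methoxy-4-(triisopropylsilyloxy)phenyl]-2,3-dihydrobenzofuran-5-carbaldehyde | COc1cc([C@H]2Oc3c(OC)cc(C=O)cc3[C@H]2CO[Si](C)(C)C(C)(C)C)ccc1O[Si](C(C)C)(C(C)C)C(C)C
F3 | step 10 | (R)-1-aryl-3-(trimethylsilyl)prop-2-yn-1-ol on C5 of the ring A unit | COc1cc([C@H]2Oc3c(OC)cc([C@@H](O)C#C[Si](C)(C)C)cc3[C@H]2CO[Si](C)(C)C(C)(C)C)ccc1O[Si](C(C)C)(C(C)C)C(C)C
F4 | step 10 | (S)-1-aryl-prop-2-yn-1-ol on C5 of the ring A unit | COc1cc([C@H]2Oc3c(OC)cc([C@@H](O)C#C)cc3[C@H]2CO[Si](C)(C)C(C)(C)C)ccc1O[Si](C(C)C)(C(C)C)C(C)C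
F5 | step 10 | (S)-1-aryl-prop-2-en-1-ol on C5 of the ring A unit (single epimer of 13) | COc1cc([C@H]2Oc3c(OC)cc([C@@H](O)C=C)cc3[C@H]2CO[Si](C)(C)C(C)(C)C)ccc1O[Si](C(C)C)(C(C)C)C(C)C
F6 | step 5 | ethyl 2-(5-bromo-3-methoxy-2-{[3-methoxy-4-(triisopropylsilyloxy)phenyl]methoxy}phenyl)acetate | CCOC(=O)Cc1cc(Br)cc(OC)c1OCc1ccc(O[Si](C(C)C)(C(C)C)C(C)C)c(OC)c1
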